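Retrosynthesis: (a) cut the central C=C of the (E)-2-alkyl-2-enal. It is the retron of an aldehyde self-condensation. Ring A and ring B are both (2S,3S,6R) and the two tethers differ by exactly one CH2, so the target is two molecules of aldehyde 16 minus water. (b) Cut the side chain at C2'=C3' (cross-metathesis with undec-10-enal) and at C6-C1' (allylsilane on an iminium ion). (c) Cut N1-C6.
Enabling feature for (c): in each ring, C3(O)-C4-C5-C6(N) is a four-carbon unit with a heteroatom on both ends, which maps onto C2-C5 of a furan. C2 with its CH3 and N1 is then an exocyclic 1-aminoethyl group. Oxidative dearomatisation of that furfurylamine (aza-Achmatowicz) frees old furan C5 as an aldehyde held Z to the C3 ketone, and N1 closes on it.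
Forward order: furfural + sulfinamide + MeMgBr give the furfurylamine, and oxidation/ring closure builds the piperidine. The C3 ketone is reduced, C4=C5 saturated and allyl placed on C6. The chain grows by metathesis/hydrogenation, two molecules join by aldol condensation, and acid removes the helpers.
Stereochemistry: C2 comes from (R)-tert-butanesulfinamide. C3 and C6 are relayed from C2, whose methyl is locked axial by A(1,3) strain with the N-sulfonyl group. The E alkene comes from the amine-catalysed condensation.
Helper group: the sulfinyl auxiliary is not removed but oxidised in the key-step flask to tert-butylsulfonyl (Bus). Bus tames N1, activates the iminium ion, enforces the axial methyl and finally leaves under acid, which the enal tolerates.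

Key step: step 3

Assumption: the C6 configuration of 7-11 is left undefined because it is erased on ionisation in step 8. Compound 15 is drawn as the E isomer, and its alkene geometry is erased in step 10.

Step 1
Reactants: 1 furfural; 2 (R)-tert-butanesulfinamide
Product: 3 (R,E)-N-(furan-2-ylmethylidene)-2-methylpropane-2-sulfinamide
Conditions: Ti(OEt)4 (2 equiv), THF, rt
Reagents that add atoms: none
Why: Lewis-acid-mediated condensation of an aldehyde with a sulfinamide, with the titanium alkoxide also scavenging water, should give the E-aldimine without touching the sulfur stereocentre.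

Step 2
Reactants: 3 sulfinyl aldimine
Product: 4 (R)-N-[(1S)-1-(furan-2-yl)ethyl]-2-methylpropane-2-sulfinamide
Conditions: MeMgBr (3 M in Et2O, 2 equiv), CH2Cl2, -48 °C; aqueous work-up
Reagents that add atoms: methylmagnesium bromide, C[Mg]Br
Why: Grignard 1,2-addition to a tert-butanesulfinyl aldimine in a non-coordinating solvent runs through a six-membered chair (Mg bound to the sulfinyl oxygen, tert-butyl and furyl equatorial), so the (R)-sulfur should deliver methyl to one face and set the carbon as S, the future C2 of both rings.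

Step 3
Reactants: 4 sulfinamide
Product: 7 (2S)-1-(tert-butylsulfonyl)-6-hydroxy-2-methyl-1,6-dihydropyridin-3(2H)-one, via Bus sulfonamide 5 (not isolated), via Z-keto-enal 6 (not isolated)
Conditions: mCPBA (2.2 equiv), CH2Cl2, 0 °C to rt
Reagents that add atoms: mCPBA (3-chloroperoxybenzoic acid), OOC(=O)c1cccc(Cl)c1
Why: The first equivalent of mCPBA oxidises the sulfinamide sulfur to the sulfonamide 5, turning the spent auxiliary into the non-basic, electron-withdrawing N-substituent the next event needs, and the second equivalent epoxidises the substituted C2=C3 bond of the furan, whose epoxide collapses with ring opening to the Z-4-oxo-enal 6. Because the Z geometry is inherited from the aromatic ring, the sulfonamide N-H and the unmasked aldehyde carbon (old furan C5, future C6) lie within reach and close by 6-exo-trig addition to the cyclic hemiaminal, which forms the N1-C6 bond; this is the aza-Achmatowicz oxidative rearrangement, well known for N-sulfonyl and N-carbamoyl furfurylamines, and mCPBA oxidation of tert-butanesulfinamides to Bus amides is equally standard. In one flask the flat heteroarene becomes the whole piperidine skeleton with three differentiated handles: the C3 ketone (future hydroxyl), the C4=C5 alkene and the C6 hemiaminal (future point of chain attachment). The only new stereocentre, C6, is under thermodynamic control (hydroxyl pseudoaxial, favoured by the anomeric effect and by avoiding A(1,3) strain with Bus) and is of no consequence because it is ionised in step 8. The step needs oxidation of sulfur and furan but not of the product, which the electron-poor enone secures, and it needs retention at C2, which is secured because A(1,3) strain holds the C2 methyl axial and the C2-H equatorial, poorly aligned with the C3 carbonyl for enolisation.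

Step 4
Reactants: 7 hemiaminal
Product: 8 (2S)-1-(tert-butylsulfonyl)-6-methoxy-2-methyl-1,6-dihydropyridin-3(2H)-one
Conditions: HC(OMe)3, BF3·OEt2 (cat.), 4 Å MS, CH2Cl2, 0 °C
Reagents that add atoms: trimethyl orthoformate, COC(OC)OC
Why: Acid-catalysed N,O-acetal exchange through the N-sulfonyliminium ion, with the orthoformate as methanol source and water scavenger, locks the ring-chain tautomerism so that the masked aldehyde survives the hydride step.

Step 5
Reactants: 8 methoxy enone
Product: 9 (2S,3S)-1-(tert-butylsulfonyl)-6-methoxy-2-methyl-1,2,3,6-tetrahydropyridin-3-ol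
Conditions: NaBH4, CeCl3·7H2O, MeOH, -40 °C
Reagents that add atoms: none
Why: In this Luche 1,2-reduction the axial C2 methyl shields one face of the adjacent C3 carbonyl, so hydride should enter anti to it and leave the new hydroxyl cis to the methyl (3S).

Step 6
Reactants: 9 allylic alcohol
Product: 10 (2S,3S)-1-(tert-butylsulfonyl)-6-methoxy-2-methylpiperidin-3-ol
Conditions: H2 (1 atm), Pd/C, EtOAc, rt
Reagents that add atoms: none
Why: Heterogeneous catalytic hydrogenation saturates the only C=C bond without creating a stereocentre, and it is done now because the later iminium ion must be a saturated half-chair for axial, chair-like attack.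

Step 7
Reactants: 10 alcohol
Product: 11 (2S,3S)-3-(tert-butyldimethylsilyloxy)-1-(tert-butylsulfonyl)-6-methoxy-2-methylpiperidine
Conditions: TBSCl, imidazole, DMF, rt
Reagents that add atoms: tert-butyldimethylsilyl chloride, CC(C)(C)[Si](C)(C)Cl
Why: Imidazole-promoted silyl ether formation masks the C3 hydroxyl against the Lewis acid of step 8, and the group falls later in the same acid treatment as Bus.

Step 8
Reactants: 11 N,O-acetal
Product: 13 (2S,3S,6S)-6-allyl-3-(tert-butyldimethylsilyloxy)-1-(tert-butylsulfonyl)-2-methylpiperidine (all-cis), via N-sulfonyliminium ion 12 (not isolated)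
Conditions: allyltrimethylsilane (3 equiv), BF3·OEt2 (1.5 equiv), CH2Cl2, -78 °C
Reagents that add atoms: allyltrimethylsilane, C=CC[Si](C)(C)C
Why: In this Hosomi-Sakurai-type allylation of an N-sulfonyliminium ion, half-chair 12 carries the C2 methyl axial (A(1,3) strain with Bus) and the silyloxy group equatorial, so stereoelectronically preferred axial attack through a chair-like transition state should place the allyl group on the same face as the methyl (2,6-cis), as known for N-arylsulfonyl analogues.

Step 9
Reactants: 13 allylpiperidine; 14 undec-10-enal (3 equiv)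
Product: 15 (10E)-12-[(2S,5S,6S)-5-(tert-butyldimethylsilyloxy)-1-(tert-butylsulfonyl)-6-methylpiperidin-2-yl]dodec-10-enal
Conditions: second-generation Grubbs catalyst (H2IMes)(PCy3)Cl2Ru=CHPh (5 mol %), 1,4-benzoquinone (10 mol %), CH2Cl2, 40 °C
Reagents that add atoms: none
Why: Olefin cross-metathesis of two unhindered terminal alkenes is driven by loss of ethylene and by the excess of the cheap partner, benzoquinone suppresses ruthenium-hydride chain walking, and 3 + 11 - 2 carbons give exactly the twelve-carbon chain.

Step 10
Reactants: 15 unsaturated aldehyde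
Product: 16 12-[(2R,5S,6S)-5-(tert-butyldimethylsilyloxy)-1-(tert-butylsulfonyl)-6-methylpiperidin-2-yl]dodecanal
Conditions: H2 (1 atm), Pd/C, EtOAc, rt
Reagents that add atoms: none
Why: Catalytic hydrogenation of a disubstituted alkene in a non-alcoholic solvent leaves the aliphatic aldehyde, sulfonamide and silyl ether untouched, and the ring carbon descriptor changes from S to R only through CIP priorities.

Step 11
Reactants: 16 aldehyde (two molecules)
Product: 17 (2E)-14-[(2R,5S,6S)-5-(tert-butyldimethylsilyloxy)-1-(tert-butylsulfonyl)-6-methylpiperidin-2-yl]-2-{10-[(2R,5S,6S)-5-(tert-butyldimethylsilyloxy)-1-(tert-butylsulfonyl)-6-methylpiperidin-2-yl]decyl}tetradec-2-enal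
Conditions: pyrrolidine (20 mol %), PhCO2H (20 mol %), toluene (1 M), rt to 40 °C
Reagents that add atoms: none
Why: In this amine/acid-catalysed homo-aldol condensation the enamine of one molecule adds Mannich-fashion to the iminium ion of the other and pyrrolidine is then eliminated, which should give the more stable E enal (C3 chain trans to CHO) while the remote, fully protected rings stay untouched.

Step 12
Reactants: 17 protected dimer
Product: 18 target, (2E)-14-[(2R,5S,6S)-5-hydroxy-6-methylpiperidin-2-yl]-2-{10-[(2R,5S,6S)-5-hydroxy-6-methylpiperidin-2-yl]decyl}tetradec-2-enal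
Conditions: TfOH (0.1 M in CH2Cl2, excess), anisole, 0 °C; then H2O/THF, rt; aq NaHCO3 work-up
Reagents that add atoms: none
Why: In this acidolysis the hindered tertiary Bus sulfonamides lose tert-butyl cation (trapped by anisole) and then SO2, the silyl ethers are cleaved by the same acid once water is added, and the alpha,beta-dialkyl enal is a poor electrophile while the liberated amines stay protonated until work-up.

Compound list
1 | furfural | O=Cc1ccco1 | starting material
2 | (R)-tert-butanesulfinamide | CC(C)(C)[S@@](=O)N | starting material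
3 | (R,E)-N-(furan-2-ylmethylidene)-2-methylpropane-2-sulfinamide | CC(C)(C)[S@@](=O)/N=C/c1ccco1 | intermediate
4 | (R)-N-[(1S)-1-(furan-2-yl)ethyl]-2-methylpropane-2-sulfinamide | CC(C)(C)[S@@](=O)N[C@@H](C)c1ccco1 | intermediate
5 | N-[(1S)-1-(furan-2-yl)ethyl]-2-methylpropane-2-sulfonamide (Bus sulfonamide, not isolated) | CC(C)(C)S(=O)(=O)N[C@@H](C)c1ccco1 | intermediate
6 | N-[(2S,4Z)-3,6-dioxohex-4-en-2-yl]-2-methylpropane-2-sulfonamide (not isolated) | CC(C)(C)S(=O)(=O)N[C@@H](C)C(=O)/C=C\C=O | intermediate
7 | (2S)-1-(tert-butylsulfonyl)-6-hydroxy-2-methyl-1,6-dihydropyridin-3(2H)-one | C[C@@H]1N(S(=O)(=O)C(C)(C)C)C(O)C=CC1=O | intermediate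
8 | (2S)-1-(tert-butylsulfonyl)-6-methoxy-2-methyl-1,6-dihydropyridin-3(2H)-one | C[C@@H]1N(S(=O)(=O)C(C)(C)C)C(OC)C=CC1=O | intermediate
9 | (2S,3S)-1-(tert-butylsulfonyl)-6-methoxy-2-methyl-1,2,3,6-tetrahydropyridin-3-ol | C[C@@H]1N(S(=O)(=O)C(C)(C)C)C(OC)C=C[C@@H]1O | intermediate
10 | (2S,3S)-1-(tert-butylsulfonyl)-6-methoxy-2-methylpiperidin-3-ol | C[C@@H]1N(S(=O)(=O)C(C)(C)C)C(OC)CC[C@@H]1O | intermediate
11 | (2S,3S)-3-(tert-butyldimethylsilyloxy)-1-(tert-butylsulfonyl)-6-methoxy-2-methylpiperidine | C[C@@H]1N(S(=O)(=O)C(C)(C)C)C(OC)CC[C@@H]1O[Si](C)(C)C(C)(C)C | intermediate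
12 | (2S,3S)-3-(tert-butyldimethylsilyloxy)-1-(tert-butylsulfonyl)-2-methyl-2,3,4,5-tetrahydropyridin-1-ium (not isolated) | C[C@@H]1[N+](S(=O)(=O)C(C)(C)C)=CCC[C@@H]1O[Si](C)(C)C(C)(C)C | intermediate
13 | (2S,3S,6S)-6-allyl-3-(tert-butyldimethylsilyloxy)-1-(tert-butylsulfonyl)-2-methylpiperidine | C[C@@H]1N(S(=O)(=O)C(C)(C)C)[C@H](CC=C)CC[C@@H]1O[Si](C)(C)C(C)(C)C | intermediate
14 | undec-10-enal | C=CCCCCCCCCC=O | starting material
15 | (10E)-12-[(2S,5S,6S)-5-(tert-butyldimethylsilyloxy)-1-(tert-butylsulfonyl)-6-methylpiperidin-2-yl]dodec-10-enal | C[C@@H]1N(S(=O)(=O)C(C)(C)C)[C@H](C/C=C/CCCCCCCCC=O)CC[C@@H]1O[Si](C)(C)C(C)(C)C | intermediate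
16 | 12-[(2R,5S,6S)-5-(tert-butyldimethylsilyloxy)-1-(tert-butylsulfonyl)-6-methylpiperidin-2-yl]dodecanal | C[C@@H]1N(S(=O)(=O)C(C)(C)C)[C@H](CCCCCCCCCCCC=O)CC[C@@H]1O[Si](C)(C)C(C)(C)C | intermediate
17 | bis(Bus), bis(TBS) protected (E)-enal dimer | C[C@@H]1N(S(=O)(=O)C(C)(C)C)[C@H](CCCCCCCCCCC/C=C(/C=O)CCCCCCCCCC[C@@H]2CC[C@H](O[Si](C)(C)C(C)(C)C)[C@H](C)N2S(=O)(=O)C(C)(C)C)CC[C@@H]1O[Si](C)(C)C(C)(C)C | intermediate
18 | CNP0177491.1 | C[C@@H]1N[C@H](CCCCCCCCCCC/C=C(/C=O)CCCCCCCCCC[C@@H]2CC[C@H](O)[C@H](C)N2)CC[C@@H]1O | target

Total step count: 12. Longest linear sequence: 12 (both halves come from the same monomer 16).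

Steps most likely to fail

1. Step 12.
- What may go wrong: the strong acid may promote attack of the scavenger on the protonated enal. Loss of the hindered sulfonyl groups may be incomplete. The hydroxyls may be re-silylated on quench.
- Fallback (sets out from 13, comes back at 18): exchange the nitrogen group before any carbonyl is present, so that the last step is a mild carbamate cleavage.
- Compound 13 is treated with TfOH/anisole and then water to give (2S,3S,6S)-6-allyl-2-methylpiperidin-3-ol F1.
- Boc2O, Et3N, THF at 60 °C gives tert-butyl (2S,3S,6S)-6-allyl-3-hydroxy-2-methylpiperidine-1-carboxylate F2.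
- Cross-metathesis with 14 under the step 9 conditions gives the N-Boc dodec-10-enal F3.
- H2, Pd/C, EtOAc gives the N-Boc dodecanal F4.
- The pyrrolidine/PhCO2H condensation, which tolerates the free secondary hydroxyl, gives the bis-Boc diol enal F5.
- TFA/CH2Cl2 at 0 °C followed by NaHCO3 gives 18.

2. Step 8.
- What may go wrong: facial selectivity may be poor. The syn-axial contact between the incoming allylsilane and the C2 methyl may divert attack through a twist-boat to the 2,6-trans series. The silyl ether may also be lost to BF3.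
- Fallback (sets out from 11, comes back at 13): set C6 by reagent control in the open chain and re-form N1-C6 by substitution with inversion.
- PPTS in acetone/H2O turns 11 into the saturated hemiaminal F6.
- The open aldehyde form of F6 undergoes Brown allylboration with Ipc2B(allyl) made from (+)-alpha-pinene (Et2O, -78 °C to rt, then NaOH/H2O2). This gives N-[(2S,3S,6R)-3-(tert-butyldimethylsilyloxy)-6-hydroxynon-8-en-2-yl]-2-methylpropane-2-sulfonamide F7.
- MsCl, Et3N, CH2Cl2 gives the secondary mesylate F8.
- KOtBu in THF closes the ring by 6-exo-tet displacement with inversion to give 13.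

3. Step 3.
- What may go wrong: over-oxidation may occur. Closure of the bulky Bus sulfonamide onto the aldehyde may be slow, so that the open keto-enal isomerises to the E form or oligomerises.
- Fallback (sets out from 4, comes back at 8): separate oxidation from ring closure through an isolable bis-acetal.
- One equivalent of mCPBA at -20 °C gives 5, now isolated.
- Br2, Na2CO3, MeOH at -40 °C gives N-[(1S)-1-(2,5-dimethoxy-2,5-dihydrofuran-2-yl)ethyl]-2-methylpropane-2-sulfonamide F9.
- Catalytic TsOH in CH2Cl2 ionises the acetal carbon and lets the sulfonamide nitrogen capture it while the ketal unravels to the ketone. This gives 8 directly and makes step 4 unnecessary.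

Further compounds
F1 | step 12 | (2S,3S,6S)-6-allyl-2-methylpiperidin-3-ol | C[C@@H]1N[C@H](CC=C)CC[C@@H]1O
F2 | step 12 | tert-butyl (2S,3S,6S)-6-allyl-3-hydroxy-2-methylpiperidine-1-carboxylate | C[C@@H]1N(C(=O)OC(C)(C)C)[C@H](CC=C)CC[C@@H]1O
F3 | step 12 | tert-butyl (2S,3S,6S)-3-hydroxy-2-methyl-6-[(2E)-12-oxododec-2-en-1-yl]piperidine-1-carboxylate | C[C@@H]1N(C(=O)OC(C)(C)C)[C@H](C/C=C/CCCCCCCCC=O)CC[C@@H]1O
F4 | step 12 | tert-butyl (2S,3S,6R)-3-hydroxy-2-methyl-6-(12-oxododecyl)piperidine-1-carboxylate | C[C@@H]1N(C(=O)OC(C)(C)C)[C@H](CCCCCCCCCCCC=O)CC[C@@H]1O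
F5 | step 12 | bis-Boc diol (E)-enal dimer | C[C@@H]1N(C(=O)OC(C)(C)C)[C@H](CCCCCCCCCCC/C=C(/C=O)CCCCCCCCCC[C@@H]2CC[C@H](O)[C@H](C)N2C(=O)OC(C)(C)C)CC[C@@H]1O
F6 | step 8 | (5S,6S)-5-(tert-butyldimethylsilyloxy)-1-(tert-butylsulfonyl)-6-methylpiperidin-2-ol | C[C@@H]1N(S(=O)(=O)C(C)(C)C)C(O)CC[C@@H]1O[Si](C)(C)C(C)(C)C
F7 | step 8 | N-[(2S,3S,6R)-3-(tert-butyldimethylsilyloxy)-6-hydroxynon-8-en-2-yl]-2-methylpropane-2-sulfonamide | C[C@H](NS(=O)(=O)C(C)(C)C)[C@H](CC[C@@H](O)CC=C)O[Si](C)(C)C(C)(C)C
F8 | step 8 | (4R,7S,8S)-7-(tert-butyldimethylsilyloxy)-8-(tert-butylsulfonylamino)non-1-en-4-yl methanesulfonate | C[C@H](NS(=O)(=O)C(C)(C)C)[C@H](CC[C@@H](OS(C)(=O)=O)CC=C)O[Si](C)(C)C(C)(C)C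
F9 | step 3 | N-[(1S)-1-(2,5-dimethoxy-2,5-dihydrofuran-2-yl)ethyl]-2-methylpropane-2-sulfonamide | CC(C)(C)S(=O)(=O)N[C@@H](C)C1(OC)C=CC(OC)O1
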